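**Plan**

- Cuts: C3–Br goes back to a C2=C3 bromoalkene and then a C3 ketone; the C13 carbinol with its vinyl group goes back to an E C13=C14 allylic alcohol; C12–C13 is an sp3–sp2 coupling on a C9 vinyl group; the decalin is cut at C5–C10 and C8–C9 together.
- Enabling feature: in ring B the methyl-bearing quaternary C10, C9 (with the C11 branch) and the C8 methyl carbinol stand in a row opposite C6–C7. That is a cyclohexene retron with C9=C10 as an E β-methyl enal and C5=C6–C7=C8(Me)(OSi) as a 1-methyl-1-silyloxydiene. Ring A is then only the tether C1–C4, whose C3 oxygen beside the C4 gem-dimethyl carbon is the carbinol/CMe2 unit of pantolactone.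
- Forward: (S)-pantolactone supplies C2–C5. The diene arm grows from C5 (Takai iodo-olefination, vinyllithium plus propylene oxide) and the enal arm from C2 (methylenation, hydroboration/Suzuki). One intramolecular Diels–Alder reaction closes rings A and B at once; a second hydroboration/Suzuki coupling adds the side chain, then C3 and C13 are adjusted.
- Stereochemistry: the pantolactone carbon (C3) selects the diene face and is erased later. The E enal with endo formyl gives C9, C10 and the trans fusion to C5; the Z dienol ether gives C8. C13 comes from a D-(−)-tartrate Sharpless epoxidation, and the equatorial C3–Br from axial hydrogen delivery in an HAT hydrogenation of the bromoalkene.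

Key step: step 13

Remarks: atoms are numbered as in labdanes (C1–C20). The configuration of the carbinol carbon brought in with propylene oxide is immaterial (it is oxidised in step 9); the (R)-epoxide is used only so that 9, 12 and 13 are single diastereomers.

**Route**

Step 1
Reactants: 1 (S)-pantolactone
Product: 2 (S)-3-(benzyloxy)-4,4-dimethyldihydrofuran-2(3H)-one
Conditions: BnOC(=NH)CCl3, TfOH (cat.), CH2Cl2/cyclohexane, 0 °C → rt
Reagents that add atoms: benzyl 2,2,2-trichloroacetimidate, ClC(Cl)(Cl)C(=N)OCc1ccccc1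
Why: Acid-catalysed trichloroacetimidate benzylation etherifies the α-hydroxy lactone without base, so the α-stereocentre cannot epimerise.

Step 2
Reactants: 2 (S)-3-(benzyloxy)-4,4-dimethyldihydrofuran-2(3H)-one
Product: 3 (3S)-3-(benzyloxy)-4,4-dimethyltetrahydrofuran-2-ol (anomer mixture)
Conditions: DIBAL-H, CH2Cl2, −78 °C; Rochelle salt
Reagents that add atoms: none
Why: Partial DIBAL reduction of a γ-lactone stops at the lactol because the tetrahedral aluminate is stable at −78 °C.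

Step 3
Reactants: 3 (3S)-3-(benzyloxy)-4,4-dimethyltetrahydrofuran-2-ol
Product: 4 (R)-3-(benzyloxy)-2,2-dimethylpent-4-en-1-ol
Conditions: Ph3PCH3Br, KOtBu (excess ylide), THF, 0 °C → rt
Reagents that add atoms: methyltriphenylphosphonium bromide, C[P+](c1ccccc1)(c1ccccc1)c1ccccc1.[Br-]
Why: Wittig methylenation traps the hydroxy-aldehyde tautomer of the lactol, turning C2 into a vinyl placeholder and freeing the neopentyl C5 alcohol; the benzyl ether cannot migrate.

Step 4
Reactants: 4 (R)-3-(benzyloxy)-2,2-dimethylpent-4-en-1-ol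
Product: 5 (R)-3-(benzyloxy)-2,2-dimethylpent-4-enal
Conditions: Dess–Martin periodinane, NaHCO3, CH2Cl2, rt
Reagents that add atoms: none
Why: Dess–Martin oxidation of a primary alcohol gives an aldehyde that has no α-hydrogen and therefore cannot enolise or epimerise.

Step 5
Reactants: 5 (R)-3-(benzyloxy)-2,2-dimethylpent-4-enal
Product: 6 (3R,5E)-3-(benzyloxy)-6-iodo-4,4-dimethylhexa-1,5-diene
Conditions: CrCl2, CHI3, THF/dioxane, 0 °C → rt
Reagents that add atoms: iodoform, IC(I)I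
Why: Takai iodo-olefination converts aldehydes into E vinyl iodides, and the α-quaternary centre should reinforce the E preference that fixes the C5=C6 geometry.

Step 6
Reactants: 6 (3R,5E)-3-(benzyloxy)-6-iodo-4,4-dimethylhexa-1,5-diene; 7 (R)-2-methyloxirane
Product: 9 (2R,4E,7R)-7-(benzyloxy)-6,6-dimethylnona-4,8-dien-2-ol, via vinyllithium 8 (not isolated)
Conditions: t-BuLi (2 equiv), Et2O, −78 °C; then BF3·OEt2, 7, −78 °C
Reagents that add atoms: none
Why: Iodine–lithium exchange keeps the alkene geometry and the BF3-assisted epoxide opening by the alkenyllithium occurs at the CH2 terminus, giving the E homoallylic alcohol (C5=C6–C7–C8(OH)–C17) faster than benzylic deprotonation can occur at −78 °C.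

Step 7
Reactants: 10 ethyl acetoacetate
Product: 11 ethyl (E)-3-{[(trifluoromethyl)sulfonyl]oxy}but-2-enoate
Conditions: Tf2O, aq. Me4NOH, hexanes, 5 °C → rt
Reagents that add atoms: trifluoromethanesulfonic anhydride, O=S(=O)(OS(=O)(=O)C(F)(F)F)C(F)(F)F
Why: O-triflation of the non-chelated tetramethylammonium enolate of a β-keto ester should give the E enol triflate (triflate trans to the ester), the geometry needed for both later couplings.

Step 8
Reactants: 9 (2R,4E,7R)-7-(benzyloxy)-6,6-dimethylnona-4,8-dien-2-ol; 11 ethyl (E)-3-{[(trifluoromethyl)sulfonyl]oxy}but-2-enoate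
Product: 13 ethyl (2E,6R,8E,11R)-6-(benzyloxy)-11-hydroxy-3,7,7-trimethyldodeca-2,8-dienoate, via B-alkyl-9-BBN adduct 12 (not isolated)
Conditions: 9-BBN (excess), THF, 0 °C → rt; then 11, PdCl2(dppf) (cat.), AsPh3, Cs2CO3, DMF/H2O, rt
Reagents that add atoms: none
Why: 9-BBN adds only to the terminal vinyl group (boron on C1) and the B-alkyl Suzuki–Miyaura coupling replaces the triflate with retention, so the C9=C10 enoate is E without an olefination mixture; the free hydroxyl merely consumes borane as a borinate that hydrolyses in the basic medium.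

Step 9
Reactants: 13 ethyl (2E,6R,8E,11R)-6-(benzyloxy)-11-hydroxy-3,7,7-trimethyldodeca-2,8-dienoate
Product: 14 ethyl (2E,6R,8E)-6-(benzyloxy)-3,7,7-trimethyl-11-oxododeca-2,8-dienoate
Conditions: Dess–Martin periodinane, NaHCO3, CH2Cl2, 0 °C → rt
Reagents that add atoms: none
Why: Buffered Dess–Martin oxidation of a homoallylic alcohol gives the β,γ-unsaturated methyl ketone without moving the C5=C6 alkene into conjugation.

Step 10
Reactants: 14 ethyl (2E,6R,8E)-6-(benzyloxy)-3,7,7-trimethyl-11-oxododeca-2,8-dienoate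
Product: 15 ethyl (2E,6R,8E,10Z)-6-(benzyloxy)-3,7,7-trimethyl-11-[(triethylsilyl)oxy]dodeca-2,8,10-trienoate
Conditions: TESOTf, Et3N, CH2Cl2, −78 °C; chromatography on Et3N-deactivated silica
Reagents that add atoms: triethylsilyl trifluoromethanesulfonate, CC[Si](CC)(CC)OS(=O)(=O)C(F)(F)F
Why: Soft enolisation removes the doubly activated C7 hydrogen to give the conjugated silyl dienol ether, the Z isomer (oxygen cis to C6) being favoured because it avoids allylic strain between the C17 methyl and C6, while the ester is inert to these conditions.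

Step 11
Reactants: 15 ethyl (2E,6R,8E,10Z)-6-(benzyloxy)-3,7,7-trimethyl-11-[(triethylsilyl)oxy]dodeca-2,8,10-trienoate
Product: 16 (2E,6R,8E,10Z)-6-(benzyloxy)-3,7,7-trimethyl-11-[(triethylsilyl)oxy]dodeca-2,8,10-trien-1-ol
Conditions: DIBAL-H, CH2Cl2, −78 °C; Rochelle salt
Reagents that add atoms: none
Why: DIBAL 1,2-reduction of the enoate gives the allylic alcohol under non-acidic conditions that a silyl enol ether tolerates.

Step 12
Reactants: 16 (2E,6R,8E,10Z)-6-(benzyloxy)-3,7,7-trimethyl-11-[(triethylsilyl)oxy]dodeca-2,8,10-trien-1-ol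
Product: 17 (2E,6R,8E,10Z)-6-(benzyloxy)-3,7,7-trimethyl-11-[(triethylsilyl)oxy]dodeca-2,8,10-trienal
Conditions: activated MnO2, CH2Cl2, rt
Reagents that add atoms: none
Why: MnO2 oxidises only the allylic alcohol, under neutral conditions, and gives the E enal without touching the dienol ether.

Step 13
Reactants: 17 (2E,6R,8E,10Z)-6-(benzyloxy)-3,7,7-trimethyl-11-[(triethylsilyl)oxy]dodeca-2,8,10-trienal
Product: 18 (1S,2S,4aS,6R,8aR)-6-(benzyloxy)-2,5,5,8a-tetramethyl-2-[(triethylsilyl)oxy]-1,2,4a,5,6,7,8,8a-octahydronaphthalene-1-carbaldehyde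
Conditions: Me2AlCl (1.2 equiv), CH2Cl2 (dilute), −78 → −30 °C; cold Et3N/aq. NaHCO3 quench
Reagents that add atoms: none
Why: Me2AlCl binds the formyl oxygen and lowers the enal LUMO, and a concerted but asynchronous [4+2] joins the enal β-carbon C10 to the unoxygenated diene terminus C5 and the α-carbon C9 to the silyloxy-bearing terminus C8, the polarisation of the two partners being matched. The closest known reaction type is the type 1 intramolecular Diels–Alder reaction of terminally activated 1,7,9-decatrienes, which gives trans-fused decalins. Ring A closes through the four-carbon tether C1–C4 in a chair-like fold as C5–C10 forms, helped by the C4 gem-dimethyl group, and ring B is the cyclohexene made by the cycloaddition itself (new C6=C7). C9 and C10 follow from suprafacial addition to the E enal (formyl and C20 methyl cis); the trans relation of C10 to C5 follows from the endo-formyl transition state; C8 follows from the Z enol ether (oxygen inside, C17 outside and so cis to C4 and the formyl group); C5 follows from attack on the diene face that leaves the C3 benzyloxy group equatorial in the chair tether. The step needs endo selectivity, which Lewis-acid activation of a terminal E formyl dienophile should secure, and diene-face selectivity, which rests on the C3 stereocentre; the minor face isomer is a diastereomer and would be removed by chromatography before C3 is oxidised. Me2AlCl is chosen because it scavenges protic acid and so should spare the silyl dienol ether and the tertiary allylic silyl ether of the product.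

Step 14
Reactants: 18 (1S,2S,4aS,6R,8aR)-6-(benzyloxy)-2,5,5,8a-tetramethyl-2-[(triethylsilyl)oxy]-1,2,4a,5,6,7,8,8a-octahydronaphthalene-1-carbaldehyde
Product: 19 (1S,2S,4aS,6R,8aR)-6-hydroxy-2,5,5,8a-tetramethyl-2-[(triethylsilyl)oxy]decahydronaphthalene-1-carbaldehyde
Conditions: H2 (1 atm), 10% Pd/C, EtOAc, rt
Reagents that add atoms: none
Why: Heterogeneous hydrogenation saturates C6=C7 and hydrogenolyses the benzyl ether in one operation, while the hindered aliphatic aldehyde and the silyl ether survive in EtOAc; no stereocentre is formed.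

Step 15
Reactants: 19 (1S,2S,4aS,6R,8aR)-6-hydroxy-2,5,5,8a-tetramethyl-2-[(triethylsilyl)oxy]decahydronaphthalene-1-carbaldehyde
Product: 20 (2R,4aR,5S,6S,8aS)-5-ethenyl-1,1,4a,6-tetramethyl-6-[(triethylsilyl)oxy]decahydronaphthalen-2-ol
Conditions: Ph3PCH3Br, KOtBu (excess ylide), THF, 0 °C → rt
Reagents that add atoms: methyltriphenylphosphonium bromide, C[P+](c1ccccc1)(c1ccccc1)c1ccccc1.[Br-]
Why: Wittig methylenation of the aldehyde gives the C11=C12 vinyl group; the formyl group is already equatorial, so reversible enolisation cannot epimerise C9, and the excess ylide covers the free C3 hydroxyl.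

Step 16
Reactants: 20 (2R,4aR,5S,6S,8aS)-5-ethenyl-1,1,4a,6-tetramethyl-6-[(triethylsilyl)oxy]decahydronaphthalen-2-ol; 11 ethyl (E)-3-{[(trifluoromethyl)sulfonyl]oxy}but-2-enoate
Product: 22 ethyl (E)-5-[(1S,2S,4aS,6R,8aR)-6-hydroxy-2,5,5,8a-tetramethyl-2-[(triethylsilyl)oxy]decahydronaphthalen-1-yl]-3-methylpent-2-enoate, via B-alkyl-9-BBN adduct 21 (not isolated)
Conditions: 9-BBN (excess), THF, rt → 50 °C; then 11, PdCl2(dppf) (cat.), AsPh3, Cs2CO3, DMF/H2O, rt
Reagents that add atoms: none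
Why: Anti-Markovnikov hydroboration puts boron on C12 and the B-alkyl Suzuki–Miyaura coupling with the E enol triflate forms C12–C13 with retention, giving the E C13=C14 enoate as a single alkene isomer.

Step 17
Reactants: 22 ethyl (E)-5-[(1S,2S,4aS,6R,8aR)-6-hydroxy-2,5,5,8a-tetramethyl-2-[(triethylsilyl)oxy]decahydronaphthalen-1-yl]-3-methylpent-2-enoate
Product: 23 ethyl (E)-3-methyl-5-[(1S,2S,4aS,8aR)-2,5,5,8a-tetramethyl-6-oxo-2-[(triethylsilyl)oxy]decahydronaphthalen-1-yl]pent-2-enoate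
Conditions: Dess–Martin periodinane, NaHCO3, CH2Cl2, rt
Reagents that add atoms: none
Why: Dess–Martin oxidation of the only free (secondary) alcohol removes the C3 stereocentre once it has done its work.

Step 18
Reactants: 23 ethyl (E)-3-methyl-5-[(1S,2S,4aS,8aR)-2,5,5,8a-tetramethyl-6-oxo-2-[(triethylsilyl)oxy]decahydronaphthalen-1-yl]pent-2-enoate
Product: 24 ethyl (E)-3-methyl-5-[(1S,2S,4aS,8aR)-2,5,5,8a-tetramethyl-2-[(triethylsilyl)oxy]-6-{[(trifluoromethyl)sulfonyl]oxy}-1,2,3,4,4a,5,8,8a-octahydronaphthalen-1-yl]pent-2-enoate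
Conditions: LiHMDS, THF, −78 °C; PhNTf2, −78 → 0 °C
Reagents that add atoms: N-phenylbis(trifluoromethanesulfonimide), O=S(=O)(N(c1ccccc1)S(=O)(=O)C(F)(F)F)C(F)(F)F
Why: The ketone can enolise only toward C2 because C4 is quaternary, and O-triflation of the kinetic lithium enolate gives the C2=C3 enol triflate; the ketone α-hydrogens are more acidic than the enoate γ-hydrogens.

Step 19
Reactants: 24 ethyl (E)-3-methyl-5-[(1S,2S,4aS,8aR)-2,5,5,8a-tetramethyl-2-[(triethylsilyl)oxy]-6-{[(trifluoromethyl)sulfonyl]oxy}-1,2,3,4,4a,5,8,8a-octahydronaphthalen-1-yl]pent-2-enoate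
Product: 25 ethyl (E)-5-[(1S,2S,4aS,8aR)-6-bromo-2,5,5,8a-tetramethyl-2-[(triethylsilyl)oxy]-1,2,3,4,4a,5,8,8a-octahydronaphthalen-1-yl]-3-methylpent-2-enoate
Conditions: Ni(OAc)2·4H2O (cat.), 1,5-cyclooctadiene, Zn (cat.), LiBr, DMA/THF, rt
Reagents that add atoms: lithium bromide, [Li+].[Br-]
Why: Nickel-catalysed halogenation of enol triflates (oxidative addition, triflate/bromide exchange, C–Br reductive elimination) gives the alkenyl bromide at room temperature and tolerates esters and silyl ethers.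

Step 20
Reactants: 25 ethyl (E)-5-[(1S,2S,4aS,8aR)-6-bromo-2,5,5,8a-tetramethyl-2-[(triethylsilyl)oxy]-1,2,3,4,4a,5,8,8a-octahydronaphthalen-1-yl]-3-methylpent-2-enoate
Product: 26 (E)-5-[(1S,2S,4aS,8aR)-6-bromo-2,5,5,8a-tetramethyl-2-[(triethylsilyl)oxy]-1,2,3,4,4a,5,8,8a-octahydronaphthalen-1-yl]-3-methylpent-2-en-1-ol
Conditions: DIBAL-H, CH2Cl2, −78 °C; Rochelle salt
Reagents that add atoms: none
Why: DIBAL 1,2-reduction of the enoate gives the E allylic alcohol and leaves the alkenyl bromide untouched.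

Step 21
Reactants: 26 (E)-5-[(1S,2S,4aS,8aR)-6-bromo-2,5,5,8a-tetramethyl-2-[(triethylsilyl)oxy]-1,2,3,4,4a,5,8,8a-octahydronaphthalen-1-yl]-3-methylpent-2-en-1-ol
Product: 27 [(2R,3R)-3-{2-[(1S,2S,4aS,8aR)-6-bromo-2,5,5,8a-tetramethyl-2-[(triethylsilyl)oxy]-1,2,3,4,4a,5,8,8a-octahydronaphthalen-1-yl]ethyl}-3-methyloxiran-2-yl]methanol
Conditions: Ti(OiPr)4 (cat.), D-(−)-diethyl tartrate, TBHP, 4 Å MS, CH2Cl2, −20 °C
Reagents that add atoms: tert-butyl hydroperoxide, CC(C)(C)OO
Why: Katsuki–Sharpless epoxidation of the E (geraniol-type) allylic alcohol with D-(−)-tartrate should deliver oxygen to the face that gives the (2R,3R)-epoxy alcohol, which sets C13 as R under reagent control; the bromoalkene is not an allylic alcohol and is not oxidised.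

Step 22
Reactants: 27 [(2R,3R)-3-{2-[(1S,2S,4aS,8aR)-6-bromo-2,5,5,8a-tetramethyl-2-[(triethylsilyl)oxy]-1,2,3,4,4a,5,8,8a-octahydronaphthalen-1-yl]ethyl}-3-methyloxiran-2-yl]methanol
Product: 28 [(2R,3R)-3-{2-[(1S,2S,4aS,6R,8aR)-6-bromo-2,5,5,8a-tetramethyl-2-[(triethylsilyl)oxy]decahydronaphthalen-1-yl]ethyl}-3-methyloxiran-2-yl]methanol
Conditions: Mn(dpm)3 (cat.), PhSiH3, TBHP, i-PrOH, rt; K2CO3/MeOH work-up
Reagents that add atoms: none
Why: Manganese-hydride HAT hydrogenation, which reduces haloalkenes without cleaving the carbon–halogen bond, adds H• to C2 to give the α-bromo radical at C3; this radical should take the second hydrogen axially on the face away from the axial C4 and C10 methyl groups, leaving bromine equatorial (3R, the thermodynamic epimer), and the bromoalkene is the only alkene present.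

Step 23
Reactants: 28 [(2R,3R)-3-{2-[(1S,2S,4aS,6R,8aR)-6-bromo-2,5,5,8a-tetramethyl-2-[(triethylsilyl)oxy]decahydronaphthalen-1-yl]ethyl}-3-methyloxiran-2-yl]methanol
Product: 29 {[(1S,2S,4aS,6R,8aR)-6-bromo-1-{2-[(2R,3S)-3-(iodomethyl)-2-methyloxiran-2-yl]ethyl}-2,5,5,8a-tetramethyldecahydronaphthalen-2-yl]oxy}triethylsilane
Conditions: I2, PPh3, imidazole, THF, 0 °C
Reagents that add atoms: iodine, II
Why: Appel-type (Garegg–Samuelsson) iodination converts the primary alcohol into the iodide under buffered conditions that leave the epoxide, the silyl ether and the hindered secondary bromide alone.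

Step 24
Reactants: 29 {[(1S,2S,4aS,6R,8aR)-6-bromo-1-{2-[(2R,3S)-3-(iodomethyl)-2-methyloxiran-2-yl]ethyl}-2,5,5,8a-tetramethyldecahydronaphthalen-2-yl]oxy}triethylsilane
Product: 30 (3R)-5-[(1S,2S,4aS,6R,8aR)-6-bromo-2,5,5,8a-tetramethyl-2-[(triethylsilyl)oxy]decahydronaphthalen-1-yl]-3-methylpent-1-en-3-ol
Conditions: Zn dust, EtOH, 60 °C
Reagents that add atoms: none
Why: Zinc inserts into the primary C–I bond and β-elimination opens the epoxide to the tertiary allylic alcohol (the route used for linalool-type alcohols); the C13–O bond is never broken, so 13R is kept, and the unactivated equatorial bromide does not react with zinc.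

Step 25
Reactants: 30 (3R)-5-[(1S,2S,4aS,6R,8aR)-6-bromo-2,5,5,8a-tetramethyl-2-[(triethylsilyl)oxy]decahydronaphthalen-1-yl]-3-methylpent-1-en-3-ol
Product: 31 (1S,2S,4aS,6R,8aR)-6-bromo-1-[(3R)-3-hydroxy-3-methylpent-4-en-1-yl]-2,5,5,8a-tetramethyldecahydronaphthalen-2-ol (CNP0150870.4)
Conditions: TBAF, THF, rt
Reagents that add atoms: none
Why: Fluoride cleaves the tertiary triethylsilyl ether; it was kept until the enoate and the epoxide were gone, because the free C8 hydroxyl would add to either of them.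

**Compound list**

1 | (S)-pantolactone | CC1(C)COC(=O)[C@H]1O | starting material
2 | (S)-3-(benzyloxy)-4,4-dimethyldihydrofuran-2(3H)-one | CC1(C)COC(=O)[C@H]1OCc1ccccc1 | intermediate
3 | (3S)-3-(benzyloxy)-4,4-dimethyltetrahydrofuran-2-ol (anomer mixture) | CC1(C)COC(O)[C@H]1OCc1ccccc1 | intermediate
4 | (R)-3-(benzyloxy)-2,2-dimethylpent-4-en-1-ol | C=C[C@@H](OCc1ccccc1)C(C)(C)CO | intermediate
5 | (R)-3-(benzyloxy)-2,2-dimethylpent-4-enal | C=C[C@@H](OCc1ccccc1)C(C)(C)C=O | intermediate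
6 | (3R,5E)-3-(benzyloxy)-6-iodo-4,4-dimethylhexa-1,5-diene | C=C[C@@H](OCc1ccccc1)C(C)(C)/C=C/I | intermediate
7 | (R)-2-methyloxirane | C[C@@H]1CO1 | starting material
8 | [(1E,4R)-4-(benzyloxy)-3,3-dimethylhexa-1,5-dien-1-yl]lithium | C=C[C@@H](OCc1ccccc1)C(C)(C)/C=C/[Li] | intermediate
9 | (2R,4E,7R)-7-(benzyloxy)-6,6-dimethylnona-4,8-dien-2-ol | C=C[C@@H](OCc1ccccc1)C(C)(C)/C=C/C[C@@H](C)O | intermediate
10 | ethyl acetoacetate | CCOC(=O)CC(C)=O | starting material
11 | ethyl (E)-3-{[(trifluoromethyl)sulfonyl]oxy}but-2-enoate | CCOC(=O)/C=C(\C)OS(=O)(=O)C(F)(F)F | intermediate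
12 | 9-[(3R,5E,8R)-3-(benzyloxy)-8-hydroxy-4,4-dimethylnon-5-en-1-yl]-9-borabicyclo[3.3.1]nonane | B1(CC[C@@H](OCc2ccccc2)C(C)(C)/C=C/C[C@@H](C)O)C2CCCC1CCC2 | intermediate
13 | ethyl (2E,6R,8E,11R)-6-(benzyloxy)-11-hydroxy-3,7,7-trimethyldodeca-2,8-dienoate | CCOC(=O)/C=C(\C)CC[C@@H](OCc1ccccc1)C(C)(C)/C=C/C[C@@H](C)O | intermediate
14 | ethyl (2E,6R,8E)-6-(benzyloxy)-3,7,7-trimethyl-11-oxododeca-2,8-dienoate | CCOC(=O)/C=C(\C)CC[C@@H](OCc1ccccc1)C(C)(C)/C=C/CC(C)=O | intermediate
15 | ethyl (2E,6R,8E,10Z)-6-(benzyloxy)-3,7,7-trimethyl-11-[(triethylsilyl)oxy]dodeca-2,8,10-trienoate | CCOC(=O)/C=C(\C)CC[C@@H](OCc1ccccc1)C(C)(C)/C=C/C=C(/C)O[Si](CC)(CC)CC | intermediate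
16 | (2E,6R,8E,10Z)-6-(benzyloxy)-3,7,7-trimethyl-11-[(triethylsilyl)oxy]dodeca-2,8,10-trien-1-ol | OC/C=C(\C)CC[C@@H](OCc1ccccc1)C(C)(C)/C=C/C=C(/C)O[Si](CC)(CC)CC | intermediate
17 | (2E,6R,8E,10Z)-6-(benzyloxy)-3,7,7-trimethyl-11-[(triethylsilyl)oxy]dodeca-2,8,10-trienal | O=C/C=C(\C)CC[C@@H](OCc1ccccc1)C(C)(C)/C=C/C=C(/C)O[Si](CC)(CC)CC | intermediate
18 | (1S,2S,4aS,6R,8aR)-6-(benzyloxy)-2,5,5,8a-tetramethyl-2-[(triethylsilyl)oxy]-1,2,4a,5,6,7,8,8a-octahydronaphthalene-1-carbaldehyde | O=C[C@H]1[C@]2(C)CC[C@@H](OCc3ccccc3)C(C)(C)[C@H]2C=C[C@]1(C)O[Si](CC)(CC)CC | intermediate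
19 | (1S,2S,4aS,6R,8aR)-6-hydroxy-2,5,5,8a-tetramethyl-2-[(triethylsilyl)oxy]decahydronaphthalene-1-carbaldehyde | O=C[C@H]1[C@]2(C)CC[C@@H](O)C(C)(C)[C@H]2CC[C@]1(C)O[Si](CC)(CC)CC | intermediate
20 | (2R,4aR,5S,6S,8aS)-5-ethenyl-1,1,4a,6-tetramethyl-6-[(triethylsilyl)oxy]decahydronaphthalen-2-ol | C=C[C@H]1[C@]2(C)CC[C@@H](O)C(C)(C)[C@H]2CC[C@]1(C)O[Si](CC)(CC)CC | intermediate
21 | (2R,4aR,5S,6S,8aS)-5-[2-(9-borabicyclo[3.3.1]nonan-9-yl)ethyl]-1,1,4a,6-tetramethyl-6-[(triethylsilyl)oxy]decahydronaphthalen-2-ol | B3(CC[C@H]1[C@]2(C)CC[C@@H](O)C(C)(C)[C@H]2CC[C@]1(C)O[Si](CC)(CC)CC)C4CCCC3CCC4 | intermediate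
22 | ethyl (E)-5-[(1S,2S,4aS,6R,8aR)-6-hydroxy-2,5,5,8a-tetramethyl-2-[(triethylsilyl)oxy]decahydronaphthalen-1-yl]-3-methylpent-2-enoate | CCOC(=O)/C=C(\C)CC[C@H]1[C@]2(C)CC[C@@H](O)C(C)(C)[C@H]2CC[C@]1(C)O[Si](CC)(CC)CC | intermediate
23 | ethyl (E)-3-methyl-5-[(1S,2S,4aS,8aR)-2,5,5,8a-tetramethyl-6-oxo-2-[(triethylsilyl)oxy]decahydronaphthalen-1-yl]pent-2-enoate | CCOC(=O)/C=C(\C)CC[C@H]1[C@]2(C)CCC(=O)C(C)(C)[C@H]2CC[C@]1(C)O[Si](CC)(CC)CC | intermediate
24 | ethyl (E)-3-methyl-5-[(1S,2S,4aS,8aR)-2,5,5,8a-tetramethyl-2-[(triethylsilyl)oxy]-6-{[(trifluoromethyl)sulfonyl]oxy}-1,2,3,4,4a,5,8,8a-octahydronaphthalen-1-yl]pent-2-enoate | CCOC(=O)/C=C(\C)CC[C@H]1[C@]2(C)CC=C(OS(=O)(=O)C(F)(F)F)C(C)(C)[C@H]2CC[C@]1(C)O[Si](CC)(CC)CC | intermediate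
25 | ethyl (E)-5-[(1S,2S,4aS,8aR)-6-bromo-2,5,5,8a-tetramethyl-2-[(triethylsilyl)oxy]-1,2,3,4,4a,5,8,8a-octahydronaphthalen-1-yl]-3-methylpent-2-enoate | CCOC(=O)/C=C(\C)CC[C@H]1[C@]2(C)CC=C(Br)C(C)(C)[C@H]2CC[C@]1(C)O[Si](CC)(CC)CC | intermediate
26 | (E)-5-[(1S,2S,4aS,8aR)-6-bromo-2,5,5,8a-tetramethyl-2-[(triethylsilyl)oxy]-1,2,3,4,4a,5,8,8a-octahydronaphthalen-1-yl]-3-methylpent-2-en-1-ol | OC/C=C(\C)CC[C@H]1[C@]2(C)CC=C(Br)C(C)(C)[C@H]2CC[C@]1(C)O[Si](CC)(CC)CC | intermediate
27 | [(2R,3R)-3-{2-[(1S,2S,4aS,8aR)-6-bromo-2,5,5,8a-tetramethyl-2-[(triethylsilyl)oxy]-1,2,3,4,4a,5,8,8a-octahydronaphthalen-1-yl]ethyl}-3-methyloxiran-2-yl]methanol | OC[C@H]1O[C@]1(C)CC[C@H]1[C@]2(C)CC=C(Br)C(C)(C)[C@H]2CC[C@]1(C)O[Si](CC)(CC)CC | intermediate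
28 | [(2R,3R)-3-{2-[(1S,2S,4aS,6R,8aR)-6-bromo-2,5,5,8a-tetramethyl-2-[(triethylsilyl)oxy]decahydronaphthalen-1-yl]ethyl}-3-methyloxiran-2-yl]methanol | OC[C@H]1O[C@]1(C)CC[C@H]1[C@]2(C)CC[C@@H](Br)C(C)(C)[C@H]2CC[C@]1(C)O[Si](CC)(CC)CC | intermediate
29 | {[(1S,2S,4aS,6R,8aR)-6-bromo-1-{2-[(2R,3S)-3-(iodomethyl)-2-methyloxiran-2-yl]ethyl}-2,5,5,8a-tetramethyldecahydronaphthalen-2-yl]oxy}triethylsilane | IC[C@H]1O[C@]1(C)CC[C@H]1[C@]2(C)CC[C@@H](Br)C(C)(C)[C@H]2CC[C@]1(C)O[Si](CC)(CC)CC | intermediate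
30 | (3R)-5-[(1S,2S,4aS,6R,8aR)-6-bromo-2,5,5,8a-tetramethyl-2-[(triethylsilyl)oxy]decahydronaphthalen-1-yl]-3-methylpent-1-en-3-ol | C=C[C@](C)(O)CC[C@H]1[C@]2(C)CC[C@@H](Br)C(C)(C)[C@H]2CC[C@]1(C)O[Si](CC)(CC)CC | intermediate
31 | (1S,2S,4aS,6R,8aR)-6-bromo-1-[(3R)-3-hydroxy-3-methylpent-4-en-1-yl]-2,5,5,8a-tetramethyldecahydronaphthalen-2-ol | C=C[C@](C)(O)CC[C@H]1[C@]2(C)CC[C@@H](Br)C(C)(C)[C@H]2CC[C@]1(C)O | target

**Count**

Total steps: 25. Longest linear sequence: 24 (steps 1–6 and 8–25 from 1; step 7 is a one-step side branch from 10 whose product is used in steps 8 and 16).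

**Steps most likely to fail**

1. Step 13 (Diels–Alder bicyclisation). The Lewis acid may strip the silyl group from the dienol ether, or promote Mukaiyama-type addition to the activated aldehyde, faster than the cycloaddition proceeds. Bond formation between the two fully substituted termini may also be slow, and discrimination of the diene faces by the C3 ether may be modest. Fallback: the same two bonds are formed at the ester oxidation level, where no aldehyde is present and stronger chloroalanes or prolonged heating are tolerated. The fallback sets out from 15. Treating 15 with Et2AlCl in CH2Cl2 at −20 → 0 °C (or heating it in toluene with BHT in a sealed, base-washed vessel) should give ethyl (1S,2S,4aS,6R,8aR)-6-(benzyloxy)-2,5,5,8a-tetramethyl-2-[(triethylsilyl)oxy]-1,2,4a,5,6,7,8,8a-octahydronaphthalene-1-carboxylate F1 through the same endo, chair-tether transition state. DIBAL reduction gives the primary alcohol [(1R,2S,4aS,6R,8aR)-6-(benzyloxy)-2,5,5,8a-tetramethyl-2-[(triethylsilyl)oxy]-1,2,4a,5,6,7,8,8a-octahydronaphthalen-1-yl]methanol F2. Buffered Dess–Martin oxidation of F2 comes back to the route at 18.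

2. Step 10 (silyl dienol ether). The enolisation may give E/Z mixtures or let the β,γ-alkene drift into conjugation, and the dienol ether may hydrolyse during the reduction, oxidation and chromatography that follow. Fallback: the order is reversed so that silylation is the last operation before the cycloaddition and the dienol ether is never carried through redox steps. The fallback sets out from 13. DIBAL reduction gives (2E,6R,8E,11R)-6-(benzyloxy)-3,7,7-trimethyldodeca-2,8-diene-1,11-diol F3. Dess–Martin oxidation of both hydroxyls gives (2E,6R,8E)-6-(benzyloxy)-3,7,7-trimethyl-11-oxododeca-2,8-dienal F4. Soft enolisation of F4 with 1.05 equiv of TESOTf and Et3N at −78 °C comes back to the route at 17. This relies on the doubly activated C7 hydrogens of the ketone being removed much faster than the vinylogous hydrogens of the enal.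

3. Step 22 (HAT hydrogenation of the bromoalkene). Hydrogen-atom transfer to the hindered, electron-poor bromoalkene may be slow, bromine may be lost, axial/equatorial control at C3 may be incomplete, or the epoxy alcohol may react. Fallback: no alkene is reduced; hydrogen is delivered instead to the α-bromo radical derived from a geminal dibromide, on the same unhindered face. The fallback sets out from 23. 1,2-Bis(tert-butyldimethylsilyl)hydrazine with catalytic Sc(OTf)3 gives ethyl (E)-5-[(1S,2S,4aS,8aR)-6-[(tert-butyldimethylsilyl)hydrazinylidene]-2,5,5,8a-tetramethyl-2-[(triethylsilyl)oxy]decahydronaphthalen-1-yl]-3-methylpent-2-enoate F5. CuBr2 and Et3N in MeOH convert F5 into ethyl (E)-5-[(1S,2S,4aS,8aR)-6,6-dibromo-2,5,5,8a-tetramethyl-2-[(triethylsilyl)oxy]decahydronaphthalen-1-yl]-3-methylpent-2-enoate F6. One equivalent of Bu3SnH with Et3B/air at −78 °C should remove one bromine and give ethyl (E)-5-[(1S,2S,4aS,6R,8aR)-6-bromo-2,5,5,8a-tetramethyl-2-[(triethylsilyl)oxy]decahydronaphthalen-1-yl]-3-methylpent-2-enoate F7, with bromine equatorial. DIBAL reduction gives (E)-5-[(1S,2S,4aS,6R,8aR)-6-bromo-2,5,5,8a-tetramethyl-2-[(triethylsilyl)oxy]decahydronaphthalen-1-yl]-3-methylpent-2-en-1-ol F8. Sharpless epoxidation of F8 with D-(−)-diethyl tartrate comes back to the route at 28.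

**Further compounds**

F1 | step 13 | ethyl (1S,2S,4aS,6R,8aR)-6-(benzyloxy)-2,5,5,8a-tetramethyl-2-[(triethylsilyl)oxy]-1,2,4a,5,6,7,8,8a-octahydronaphthalene-1-carboxylate | CCOC(=O)[C@H]1[C@]2(C)CC[C@@H](OCc3ccccc3)C(C)(C)[C@H]2C=C[C@]1(C)O[Si](CC)(CC)CC
F2 | step 13 | [(1R,2S,4aS,6R,8aR)-6-(benzyloxy)-2,5,5,8a-tetramethyl-2-[(triethylsilyl)oxy]-1,2,4a,5,6,7,8,8a-octahydronaphthalen-1-yl]methanol | OC[C@H]1[C@]2(C)CC[C@@H](OCc3ccccc3)C(C)(C)[C@H]2C=C[C@]1(C)O[Si](CC)(CC)CC
F3 | step 10 | (2E,6R,8E,11R)-6-(benzyloxy)-3,7,7-trimethyldodeca-2,8-diene-1,11-diol | OC/C=C(\C)CC[C@@H](OCc1ccccc1)C(C)(C)/C=C/C[C@@H](C)O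
F4 | step 10 | (2E,6R,8E)-6-(benzyloxy)-3,7,7-trimethyl-11-oxododeca-2,8-dienal | O=C/C=C(\C)CC[C@@H](OCc1ccccc1)C(C)(C)/C=C/CC(C)=O
F5 | step 22 | ethyl (E)-5-[(1S,2S,4aS,8aR)-6-[(tert-butyldimethylsilyl)hydrazinylidene]-2,5,5,8a-tetramethyl-2-[(triethylsilyl)oxy]decahydronaphthalen-1-yl]-3-methylpent-2-enoate (C=N geometry not defined) | CCOC(=O)/C=C(\C)CC[C@H]1[C@]2(C)CCC(=NN[Si](C)(C)C(C)(C)C)C(C)(C)[C@H]2CC[C@]1(C)O[Si](CC)(CC)CC
F6 | step 22 | ethyl (E)-5-[(1S,2S,4aS,8aR)-6,6-dibromo-2,5,5,8a-tetramethyl-2-[(triethylsilyl)oxy]decahydronaphthalen-1-yl]-3-methylpent-2-enoate | CCOC(=O)/C=C(\C)CC[C@H]1[C@]2(C)CCC(Br)(Br)C(C)(C)[C@H]2CC[C@]1(C)O[Si](CC)(CC)CC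
F7 | step 22 | ethyl (E)-5-[(1S,2S,4aS,6R,8aR)-6-bromo-2,5,5,8a-tetramethyl-2-[(triethylsilyl)oxy]decahydronaphthalen-1-yl]-3-methylpent-2-enoate | CCOC(=O)/C=C(\C)CC[C@H]1[C@]2(C)CC[C@@H](Br)C(C)(C)[C@H]2CC[C@]1(C)O[Si](CC)(CC)CC
F8 | step 22 | (E)-5-[(1S,2S,4aS,6R,8aR)-6-bromo-2,5,5,8a-tetramethyl-2-[(triethylsilyl)oxy]decahydronaphthalen-1-yl]-3-methylpent-2-en-1-ol | OC/C=C(\C)CC[C@H]1[C@]2(C)CC[C@@H](Br)C(C)(C)[C@H]2CC[C@]1(C)O[Si](CC)(CC)CC
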